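**Remark (chemistry):** ring A is numbered from the ester-bearing carbon (C1; hydroxyls on C2 and C4, ether oxygen on C6) and ring B from the carbonyl carbon next to the aryloxy-bearing carbon (C1 and C4 carbonyls, C2 aryloxy, C3 methoxy, C5 and C6 prenyl); the target has no stereocentre and no stereogenic double bond; the acetylated precursor of the key step is kept as it stands, but ring A is carried as its dibenzyl ether until the quinone has been reduced, so that no aryl acetate is exposed to a phenoxide.

## Structural features

Atrovirinone (16) consists of two six-membered carbocycles joined through one ether oxygen. Ring A is a methyl benzoate with free hydroxyls on C2 and C4 and the bridging oxygen on C6; ring B is a 1,4-benzoquinone with the aryloxy group on C2, a methoxy group on C3 and two 3-methylbut-2-enyl (prenyl) groups on the adjacent carbons C5 and C6. There is no stereocentre, and each alkene ends in two identical methyl groups, so the problem is one of regiochemistry and functional-group compatibility only. The aryloxyquinone is a vinylogous aryl ester from which methoxide or amines can expel the ring A phenoxide, and the quinone is sensitive to base and to reductants. The prenyl alkenes are attacked by acid (chroman formation with an ortho hydroxyl of the hydroquinone), by electrophilic bromine and by radicals, and the hydroquinone form is air-sensitive. The real difficulty is threefold: ring B is fully substituted with four kinds of substituent in a fixed order; the ether must be made at the hindered, hydrogen-bonded oxygen ortho to the ester of ring A and not at the more reactive para oxygen; and two neighbouring linear prenyl groups cannot be introduced reliably by Friedel–Crafts or Claisen chemistry. Each prenyl group is a ring-bound CH2 attached to a 2-methylpropenyl unit, so the CH2 carbons on C5 and C6 of ring B map onto the two methyl groups of 2,3-dimethylhydroquinone. The key step exploits this: once ring B has no ring hydrogen, only those two methyl groups can be brominated, and both CH2–CH= bonds are then made by palladium-catalysed coupling of the benzylic bromides with an alkenyltin reagent.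

## Logic of the disconnections

16 back to 15 and 14: no skeletal bond is cut; the quinone is taken back to the hydroquinone and the four phenolic O–H bonds to O–acetyl bonds. The reason is that the vinylogous ester of 16 would not survive radicals, tin reagents or palladium, whereas the tetraacetate 14 is inert to all three. The gain is a single protecting group removed in one operation. The demand is that deacetylation is run without oxygen, so that no quinone ever meets methoxide, and that the oxidation of 15 is neutral and non-nucleophilic.

14 back to 10 and 13: the two CH2–CH= bonds on C5 and C6 of ring B are cut. Cutting here removes both prenyl groups at once and leaves carbons that derive from ring methyl groups, and it avoids every ambiguity of electrophilic prenylation. The forward step must couple both benzylic bromides of 10 without 1,4-debromination and without touching acetates, ester or diaryl ether.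

13 back to 11 through 12: the Sn–C bond is cut. This traces the tin reagent to a commercial alkenyl bromide in one step; the demand is only a clean magnesium insertion.

10 back to 9: the two benzylic C–Br bonds are cut. Ring B of 9 has no ring hydrogen and its two methyl groups are the only benzylic C–H bonds in the molecule, and the four acetates keep both rings electron-poor. The demand is control of stoichiometry, so that one bromine and no more enters each methyl group.

9 back to 7 through 8: four O–acetyl bonds are cut and ring B is returned to the quinone level, with ring A as its dibenzyl ether. The quinone level is needed for the ether-forming step but cannot be carried further. One hydrogenation is asked to reduce the quinone and remove both benzyl groups, and the air-sensitive 8 must be acetylated before it sees oxygen.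

7 back to 4 and 6: the bond between C2 of ring B and the ether oxygen is cut. This splits the molecule into two halves of similar size and uses the quinone as a vinylogous acyl bromide, so no copper-mediated arylation of a hexasubstituted arene is needed. The regiochemistry on ring A is fixed by the single free hydroxyl of 6. The demand is that the phenoxide displaces bromide and not methoxide.

4 back to 3 and then to 1 through 2: the C3–OMe bond and the two ring C–Br bonds are cut. The dibromide 3 is symmetrical, so the first substitution has no regiochemical choice. Methoxide goes in first because it is the stronger nucleophile and would attack the aryloxy group if it came second. The demand is that substitution stops after one bromide.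

6 back to 5: two O–benzyl bonds are cut. The hydrogen bond between the ester carbonyl and one ortho hydroxyl leaves exactly that hydroxyl free; the demand is two equivalents of benzyl bromide and a weak base.

## Other disconnections considered

Alternative 1: The ester C–O bond of ring A is reconnected to the oxygen on C1 of ring B, giving the depsidone A2, and that oxygen is then removed, giving the xanthone A1 in which the carbonyl carbon is bonded directly to C1 of ring B. In the forward direction alkaline H2O2 would add to the xanthone carbonyl of A1, and the ring B carbon para to the phenoxide on C4 would migrate from carbon to oxygen. This expands the pyranone to the seven-membered lactone of A2; methanolysis, removal of the methoxymethyl groups and oxidation would then lead to 16.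
- In its favour: the ester and the oxygen on C1 of ring B arise in one event, the tricycle fixes which ring A oxygen carries ring B, and no tin is used. On the regiochemistry of the ether this plan is the better one, since no selective protection of ring A is needed.
- Against it: the xanthone carbonyl is a doubly vinylogous ester and a poor electrophile. Dakin-type oxidation is established for para-hydroxyaryl aldehydes and alkyl ketones, not for xanthones. Ring A, with two alkoxy donors, could migrate in competition, and an electron-rich phenoxide may be oxidised by H2O2 at the ring. A1 must already carry two adjacent prenyl groups, so the prenylation problem is only moved, and acid removal of the methoxymethyl groups next to free hydroxyls and prenyl groups invites chroman formation.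
- Comparison: the chosen plan rests on well-precedented reaction types at every stage, while this key step would be unproven on its substrate class. In step economy the alternative is the weaker, because A1 itself would need a long synthesis.

Alternative 2: Ring A is dismantled at its C1–C2 and C5–C6 bonds, leaving the aryloxy ynoate A3 and Chan's diene A4. In the forward direction the methylene end of A4 would bond to the aryloxy-bearing β-carbon of A3 and the ketene acetal carbon to the α-carbon, in a concerted or a stepwise sense. Loss of methanol would then aromatise the ring to A5, with the ring A hydroxyls free after work-up; removal of the two silyl groups of A5 gives 15.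
- In its favour: the whole substitution pattern of ring A follows from polarity matching, with no protecting group on ring A. On this point the alternative is better than the chosen plan, and the endgame is equal, since both pass through 15.
- Against it: A3 is a push–pull alkyne whose oxygen donor lowers its reactivity as a dienophile, and aryl ynol ethers of a hindered, fully substituted phenol are laborious to prepare. The ring B half must be made with both prenyl groups, two silyl ethers, one methyl ether and one free hydroxyl already differentiated.
- Comparison: structurally the plan is elegant for ring A but leaves ring B harder than in the chosen route. Mechanistically the cycloaddition is less secure than an addition–elimination on a bromoquinone. The step count would be higher, because four ring B oxygens must be told apart.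

Alternative 3: The ether bond at C6 of ring A and the bond from C1 of ring A to the carboxyl carbon are cut together, leaving the ring B phenol A6, the silyl triflate A7 and CO2. In the forward direction CsF would release the aryne from A7, and the phenoxide of A6 would add at the aryne carbon remote from the neighbouring methoxymethoxy group. The aryl anion so formed, flanked by two oxygen-bearing carbons, would capture CO2 to give the acid A8.
- In its favour: two bonds of ring A form in one step with the well-established regiochemistry of 3-alkoxyarynes, the union is highly convergent, and no acyl or quinone group is present to interfere. At the ether-forming stage it is the equal of the chosen plan, and better in that the carboxyl carbon is set at the same time.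
- Against it: A6 is a phenoxide with two ortho methoxy groups and binds CO2 reversibly itself, the aryl anion can be protonated before it meets CO2, and three-component aryne carboxylations are most secure with nitrogen nucleophiles. A6 again needs both prenyl groups and A7 several steps of its own. After A8 come esterification, acid removal of the methoxymethyl groups in the presence of the alkenes, and oxidative demethylation with (NH4)2Ce(NO3)6 beside free ring A phenols, with a choice between para- and ortho-quinone.
- Comparison: the chosen plan has the gentler endgame (Ag2O on a hydroquinone) and the shorter overall count; the alternative has the more convergent union.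

Key step: step 8

## Route

Step 1
Reactants: 1 2,3-dimethylhydroquinone
Product: 3 2,3-dibromo-5,6-dimethyl-1,4-benzoquinone, via 2,3-dibromo-5,6-dimethylhydroquinone 2 (not isolated)
Conditions: Br2 (2.1 equiv), AcOH, rt; then aq FeCl3 (2.5 equiv), rt
Reagents that add atoms: bromine, BrBr
Why: Electrophilic aromatic bromination of the electron-rich hydroquinone fills the only two free ring positions, and FeCl3 then oxidises the hydroquinone to the quinone; whichever order bromination and oxidation take in the flask, the material should converge on 3 because no other ring position is open.

Step 2
Reactants: 3 2,3-dibromo-5,6-dimethyl-1,4-benzoquinone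
Product: 4 2-bromo-3-methoxy-5,6-dimethyl-1,4-benzoquinone
Conditions: NaOMe (1.0 equiv, slow addition), MeOH–THF, −40 → 0 °C
Reagents that add atoms: sodium methoxide, C[O-].[Na+]
Why: Addition–elimination (nucleophilic vinylic substitution) of methoxide at a bromine-bearing quinone carbon; the dibromide is symmetrical, so there is no regiochemical choice, and the methoxy group then donates into the quinone and slows a second substitution, so one equivalent at low temperature should stop at 4.

Step 3
Reactants: 5 methyl 2,4,6-trihydroxybenzoate
Product: 6 methyl 2,4-bis(benzyloxy)-6-hydroxybenzoate
Conditions: BnBr (2.05 equiv), K2CO3, acetone, reflux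
Reagents that add atoms: benzyl bromide, BrCc1ccccc1
Why: Williamson O-benzylation under weak base; the para hydroxyl is the most acidic and reacts first, one ortho hydroxyl follows, and the last one is held in a hydrogen bond to the ester carbonyl and stays free, the usual pattern for 2,4,6-trihydroxyaryl carbonyl compounds.

Step 4
Reactants: 4 2-bromo-3-methoxy-5,6-dimethyl-1,4-benzoquinone; 6 methyl 2,4-bis(benzyloxy)-6-hydroxybenzoate
Product: 7 methyl 2,4-bis(benzyloxy)-6-[(3-methoxy-5,6-dimethyl-1,4-benzoquinon-2-yl)oxy]benzoate
Conditions: K2CO3 (1.2 equiv), DMF, 0 °C → rt
Reagents that add atoms: none
Why: Addition–elimination of the phenoxide of 6 on the bromoquinone; 6 has one free oxygen only, so the ether must form ortho to the ester, and attack at the methoxy-bearing carbon is unproductive because that adduct would expel the aryloxide again, whereas at the bromine-bearing carbon bromide leaves irreversibly.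

Step 5
Reactants: 7 methyl 2,4-bis(benzyloxy)-6-[(3-methoxy-5,6-dimethyl-1,4-benzoquinon-2-yl)oxy]benzoate
Product: 9 methyl 2,4-diacetoxy-6-(2,5-diacetoxy-6-methoxy-3,4-dimethylphenoxy)benzoate, via tetrahydroxy diaryl ether 8 (not isolated)
Conditions: H2 (1 atm), Pd/C (palladium on carbon), EtOAc, rt; then Ac2O, pyridine, DMAP (cat.), rt, air excluded throughout
Reagents that add atoms: acetic anhydride, CC(=O)OC(C)=O
Why: Catalytic hydrogenation reduces the quinone to the hydroquinone and hydrogenolyses both benzyl ethers; acetylation of the four phenols in the same flask, before any contact with air, should give the tetraacetate, with DMAP helping at the hindered ring B hydroxyls.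

Step 6
Reactants: 9 methyl 2,4-diacetoxy-6-(2,5-diacetoxy-6-methoxy-3,4-dimethylphenoxy)benzoate
Product: 10 methyl 2,4-diacetoxy-6-[2,5-diacetoxy-3,4-bis(bromomethyl)-6-methoxyphenoxy]benzoate
Conditions: NBS (2.1 equiv), AIBN (cat.), PhCF3, 85 °C
Reagents that add atoms: N-bromosuccinimide, O=C1CCC(=O)N1Br
Why: Wohl–Ziegler benzylic bromination; ring B has no ring hydrogen, its two methyl groups are the only benzylic C–H bonds in the molecule, and the acetates keep both rings too electron-poor for ionic ring bromination, so about two equivalents of NBS should place one bromine on each methyl group.

Step 7
Reactants: 11 1-bromo-2-methylprop-1-ene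
Product: 13 tributyl(2-methylprop-1-enyl)stannane, via (2-methylprop-1-enyl)magnesium bromide 12 (not isolated)
Conditions: Mg, THF, reflux; then Bu3SnCl, 0 °C → rt
Reagents that add atoms: tributyltin chloride, CCCC[Sn](Cl)(CCCC)CCCC
Why: Grignard formation from the alkenyl bromide followed by substitution at tin; the alkene carries two identical methyl groups, so no double-bond geometry is at stake.

Step 8
Reactants: 10 methyl 2,4-diacetoxy-6-[2,5-diacetoxy-3,4-bis(bromomethyl)-6-methoxyphenoxy]benzoate; 13 tributyl(2-methylprop-1-enyl)stannane
Product: 14 methyl 2,4-diacetoxy-6-[2,5-diacetoxy-6-methoxy-3,4-bis(3-methylbut-2-enyl)phenoxy]benzoate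
Conditions: 13 (3 equiv), Pd(PPh3)4 (10 mol %), degassed toluene, 100 °C, Ar
Reagents that add atoms: none
Why: Zerovalent palladium inserts into one benzylic C–Br bond to give a benzyl complex of divalent palladium, the 2-methylpropenyl group is transferred from tin with release of Bu3SnBr, and reductive elimination forms the CH2–CH= bond and returns zerovalent palladium; the same cycle then runs at the neighbouring bromomethyl group. The closest known reaction type is the Stille coupling of benzylic bromides with alkenylstannanes (sp3–sp2), including twofold coupling of bis(bromomethyl)arenes. No ring is closed and no stereocentre is formed, and the new alkenes have two identical methyl groups. The constitutional selectivity needed is linear prenylation at carbon, which is secured because the alkenyl group can bond only through its tin-bearing carbon, so neither reverse prenyl groups nor O-alkylated products can arise. The chemoselectivity needed is coupling of both bromides in preference to 1,4-debromination to an ortho-quinodimethane or to homocoupling, which an excess of 13 and the absence of any base or reductant should secure. The benzyl–palladium intermediate has no β-hydrogen, so β-hydride elimination is excluded. The neutral medium should leave the four aryl acetates, the methyl ester and the diaryl ether untouched.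

Step 9
Reactants: 14 methyl 2,4-diacetoxy-6-[2,5-diacetoxy-6-methoxy-3,4-bis(3-methylbut-2-enyl)phenoxy]benzoate
Product: 15 methyl 2-[2,5-dihydroxy-6-methoxy-3,4-bis(3-methylbut-2-enyl)phenoxy]-4,6-dihydroxybenzoate
Conditions: K2CO3 (2 equiv), degassed MeOH, 0 °C → rt, Ar; then AcOH
Reagents that add atoms: none
Why: Base-catalysed transesterification of the four aryl acetates to methanol (Zemplén-type deacetylation); methanol as solvent makes exchange at the methyl ester degenerate and disfavours lactonisation, the prenyl groups are inert to base, and exclusion of oxygen keeps ring B at the hydroquinone level so that no quinone meets methoxide.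

Step 10
Reactants: 15 methyl 2-[2,5-dihydroxy-6-methoxy-3,4-bis(3-methylbut-2-enyl)phenoxy]-4,6-dihydroxybenzoate
Product: 16 atrovirinone, methyl 2,4-dihydroxy-6-{[3-methoxy-5,6-bis(3-methylbut-2-enyl)-1,4-benzoquinon-2-yl]oxy}benzoate
Conditions: Ag2O, Na2SO4, Et2O, rt, dark
Reagents that add atoms: none
Why: Two-electron oxidation of a para-hydroquinone to the para-quinone by Ag2O under neutral, non-nucleophilic conditions; only ring B has para-disposed hydroxyls, so ring A, the prenyl alkenes and the newly formed vinylogous aryl ester should be left alone.

## Compound list

1 | 2,3-dimethylhydroquinone | Cc1c(C)c(O)ccc1O | starting material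
2 | 2,3-dibromo-5,6-dimethylhydroquinone | Cc1c(C)c(O)c(Br)c(Br)c1O | intermediate
3 | 2,3-dibromo-5,6-dimethyl-1,4-benzoquinone | CC1=C(C)C(=O)C(Br)=C(Br)C1=O | intermediate
4 | 2-bromo-3-methoxy-5,6-dimethyl-1,4-benzoquinone | COC1=C(Br)C(=O)C(C)=C(C)C1=O | intermediate
5 | methyl 2,4,6-trihydroxybenzoate | COC(=O)c1c(O)cc(O)cc1O | starting material
6 | methyl 2,4-bis(benzyloxy)-6-hydroxybenzoate | COC(=O)c1c(O)cc(OCc2ccccc2)cc1OCc1ccccc1 | intermediate
7 | methyl 2,4-bis(benzyloxy)-6-[(3-methoxy-5,6-dimethyl-1,4-benzoquinon-2-yl)oxy]benzoate | COC(=O)c1c(OCc2ccccc2)cc(OCc2ccccc2)cc1OC1=C(OC)C(=O)C(C)=C(C)C1=O | intermediate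
8 | methyl 2-(2,5-dihydroxy-6-methoxy-3,4-dimethylphenoxy)-4,6-dihydroxybenzoate (tetrahydroxy diaryl ether) | COC(=O)c1c(O)cc(O)cc1Oc1c(OC)c(O)c(C)c(C)c1O | intermediate
9 | methyl 2,4-diacetoxy-6-(2,5-diacetoxy-6-methoxy-3,4-dimethylphenoxy)benzoate | COC(=O)c1c(OC(C)=O)cc(OC(C)=O)cc1Oc1c(OC)c(OC(C)=O)c(C)c(C)c1OC(C)=O | intermediate
10 | methyl 2,4-diacetoxy-6-[2,5-diacetoxy-3,4-bis(bromomethyl)-6-methoxyphenoxy]benzoate | COC(=O)c1c(OC(C)=O)cc(OC(C)=O)cc1Oc1c(OC)c(OC(C)=O)c(CBr)c(CBr)c1OC(C)=O | intermediate
11 | 1-bromo-2-methylprop-1-ene | CC(C)=CBr | starting material
12 | (2-methylprop-1-enyl)magnesium bromide | CC(C)=C[Mg]Br | intermediate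
13 | tributyl(2-methylprop-1-enyl)stannane | CC(C)=C[Sn](CCCC)(CCCC)CCCC | intermediate
14 | methyl 2,4-diacetoxy-6-[2,5-diacetoxy-6-methoxy-3,4-bis(3-methylbut-2-enyl)phenoxy]benzoate | COC(=O)c1c(OC(C)=O)cc(OC(C)=O)cc1Oc1c(OC)c(OC(C)=O)c(CC=C(C)C)c(CC=C(C)C)c1OC(C)=O | intermediate
15 | methyl 2-[2,5-dihydroxy-6-methoxy-3,4-bis(3-methylbut-2-enyl)phenoxy]-4,6-dihydroxybenzoate (atrovirinone hydroquinone) | COC(=O)c1c(O)cc(O)cc1Oc1c(OC)c(O)c(CC=C(C)C)c(CC=C(C)C)c1O | intermediate
16 | atrovirinone | COC(=O)c1c(O)cc(O)cc1OC1=C(OC)C(=O)C(CC=C(C)C)=C(CC=C(C)C)C1=O | target

## Step count and least certain steps

Total step count: 10. Longest linear sequence: 8 steps (steps 1, 2, 4, 5, 6, 8, 9, 10, from 1 to 16); the ring A branch (step 3) and the tin reagent (step 7) join it at steps 4 and 8.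

**Step 8 (key step).** The most likely failure is reductive 1,4-elimination: after the first oxidative addition the benzylpalladium species sits next to a second bromomethyl group and may expel bromide to form an ortho-quinodimethane, which would oligomerise. This would happen if transmetalation from the hindered alkenyltin is slow at the temperature required; homocoupling of benzyl groups and migration of the new double bond into conjugation are lesser risks. The fallback replaces tin by zinc and so changes the transmetalation that limits the rate. It sets out from 10 and from the Grignard reagent 12. ZnBr2 in THF would convert 12 into bromo(2-methylprop-1-enyl)zinc F1, and a Negishi coupling of 10 with F1 under Pd(PPh3)4 at room temperature would follow. Transfer from zinc is much faster than from tin, so the benzylpalladium intermediate should be intercepted before it can eliminate, and alkenylzinc halides tolerate esters. The fallback returns to the route at 14.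

**Step 4.** The most likely failure is slow addition of the hydrogen-bonded, doubly ortho-substituted phenoxide to a quinone that the methoxy group has made less electrophilic. Base-induced decay of the quinone (enolisation at its methyl groups and self-condensation) could then overtake the substitution. The fallback reverses the order of the two substitutions and sets out from 3 and 6. The phenoxide of 6 would be offered the more electrophilic dibromide 3 (K2CO3, DMF, 0 °C) to give methyl 2,4-bis(benzyloxy)-6-[(3-bromo-5,6-dimethyl-1,4-benzoquinon-2-yl)oxy]benzoate F2. The small, strong nucleophile methoxide (NaOMe, 1 equiv, MeOH–THF, −40 °C) would then replace the remaining bromide; the benzyl ethers of ring A tolerate it. The fallback returns to the route at 7 and bypasses step 2 as well.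

**Step 6.** The most likely failure is over-bromination to geminal dibromides running alongside incomplete bromination of the second methyl group, because the rates of the first and second hydrogen abstraction at a benzylic carbon differ little. The fallback gives up stopping at the right stage and sets out from 9. An excess of NBS would drive the bromination past 10, in the limit to methyl 2,4-diacetoxy-6-[2,5-diacetoxy-3,4-bis(dibromomethyl)-6-methoxyphenoxy]benzoate F3. Diethyl phosphite and iPr2NEt (THF, 0 °C) would then reduce each dibromomethyl group selectively back to bromomethyl by halophilic attack of the phosphite, so that all over-brominated material converges. The fallback returns to the route at 10.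

**Step 9.** The most likely failure is premature oxidation of the electron-rich hydroquinone by traces of oxygen while methoxide is present, followed by displacement of the ring A phenoxide from the quinone so formed; lactonisation of a ring B phenoxide onto the ester is a lesser risk. The fallback replaces alkoxide transesterification by aminolysis and sets out from 14. Hydrazine hydrate in degassed THF–MeOH at 0 °C would transfer the four acetyl groups to nitrogen; no alkoxide is present, and hydrazine is itself a reductant that keeps ring B at the hydroquinone level. The hindered, hydrogen-bonded methyl ester should not react in the cold. The fallback makes no new compound and returns to the route at 15.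

## Further compounds

F1 | step 8 | bromo(2-methylprop-1-enyl)zinc | CC(C)=C[Zn]Br
F2 | step 4 | methyl 2,4-bis(benzyloxy)-6-[(3-bromo-5,6-dimethyl-1,4-benzoquinon-2-yl)oxy]benzoate | COC(=O)c1c(OCc2ccccc2)cc(OCc2ccccc2)cc1OC1=C(Br)C(=O)C(C)=C(C)C1=O
F3 | step 6 | methyl 2,4-diacetoxy-6-[2,5-diacetoxy-3,4-bis(dibromomethyl)-6-methoxyphenoxy]benzoate | COC(=O)c1c(OC(C)=O)cc(OC(C)=O)cc1Oc1c(OC)c(OC(C)=O)c(C(Br)Br)c(C(Br)Br)c1OC(C)=O
F0 | step 9 | none | none
A1 | alternative 1 | 6-hydroxy-5-methoxy-1,3-bis(methoxymethoxy)-7,8-bis(3-methylbut-2-enyl)xanthen-9-one | O=C1c2c(CC=C(C)C)c(CC=C(C)C)c(O)c(OC)c2Oc2cc(OCOC)cc(OCOC)c21
A2 | alternative 1 | depsidone (dibenzo[b,e][1,4]dioxepin-11-one) with the lactone oxygen on C1 of ring B, hydroxyl on C4, methoxy on C3, prenyl groups on C5 and C6 of ring B and two methoxymethyl ethers on ring A | O=C1Oc2c(CC=C(C)C)c(CC=C(C)C)c(O)c(OC)c2Oc2cc(OCOC)cc(OCOC)c21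
A3 | alternative 2 | methyl 3-[2,5-bis(tert-butyldimethylsilyloxy)-6-methoxy-3,4-bis(3-methylbut-2-enyl)phenoxy]prop-2-ynoate | COC(=O)C#COc1c(OC)c(O[Si](C)(C)C(C)(C)C)c(CC=C(C)C)c(CC=C(C)C)c1O[Si](C)(C)C(C)(C)C
A4 | alternative 2 | Chan's diene, 1-methoxy-1,3-bis(trimethylsilyloxy)buta-1,3-diene | COC(O[Si](C)(C)C)=CC(=C)O[Si](C)(C)C
A5 | alternative 2 | methyl 2-[2,5-bis(tert-butyldimethylsilyloxy)-6-methoxy-3,4-bis(3-methylbut-2-enyl)phenoxy]-4,6-dihydroxybenzoate | COC(=O)c1c(O)cc(O)cc1Oc1c(OC)c(O[Si](C)(C)C(C)(C)C)c(CC=C(C)C)c(CC=C(C)C)c1O[Si](C)(C)C(C)(C)C
A6 | alternative 3 | 2,3,6-trimethoxy-4,5-bis(3-methylbut-2-enyl)phenol | Oc1c(OC)c(OC)c(CC=C(C)C)c(CC=C(C)C)c1OC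
A7 | alternative 3 | 3,5-bis(methoxymethoxy)-2-(trimethylsilyl)phenyl trifluoromethanesulfonate | COCOc1cc(OCOC)c([Si](C)(C)C)c(OS(=O)(=O)C(F)(F)F)c1
A8 | alternative 3 | 2-[2,3,6-trimethoxy-4,5-bis(3-methylbut-2-enyl)phenoxy]-4,6-bis(methoxymethoxy)benzoic acid | OC(=O)c1c(OCOC)cc(OCOC)cc1Oc1c(OC)c(OC)c(CC=C(C)C)c(CC=C(C)C)c1OC
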